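**Retrosynthetic overview**
- The target is traced back to an oxazole-4-carboxylic acid. The iodine on oxazole C4 is installed last by ipso-iododecarboxylation, so its position is fixed by a carboxyl group on the same carbon.
- The oxazole is the only ring built; indole and pyrrole are bought. It is cut at O1–C5 to an N-(pyrrole-2-carbonyl)tryptophan methyl ester. The strategy rests on this mapping: oxazole C5 (bearing the indol-3-yl), C4 and N3 are the beta carbon, alpha carbon and nitrogen of the tryptophan; C2 with its pyrrol-2-yl is the N-acyl carbon; the C4 ester is the amino acid carboxyl.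
- The N-acyl tryptophan ester comes from an acylaminomalonate by mono-hydrolysis and decarboxylation.
- The acylaminomalonate is assembled from the gramine of 6-bromo-4-methoxyindole (Mannich) and dimethyl 2-(pyrrole-2-carboxamido)malonate (amide coupling).

Key step: step 5

Assumption: the target is achiral, so the tryptophan intermediates are made racemic (the alpha carbon becomes sp2 oxazole C4); 6-bromo-4-methoxy-1H-indole, 1H-pyrrole-2-carboxylic acid and dimethyl aminomalonate hydrochloride are taken as purchasable.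

**Route**

Step 1
Reactants: 1 6-bromo-4-methoxy-1H-indole
Product: 2 1-(6-bromo-4-methoxy-1H-indol-3-yl)-N,N-dimethylmethanamine (the gramine)
Conditions: CH2O (37% aq), Me2NH (40% aq), AcOH, 0 °C to rt
Reagents that add atoms: formaldehyde, C=O; dimethylamine, CNC
Why: Mannich reaction, in which the iminium ion from formaldehyde and dimethylamine attacks indole C3, the most nucleophilic position, and the peri methoxy group should only slow it.

Step 2
Reactants: 3 1H-pyrrole-2-carboxylic acid; 4 dimethyl aminomalonate hydrochloride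
Product: 6 dimethyl 2-(1H-pyrrole-2-carboxamido)malonate, via acyl imidazole 5 (not isolated)
Conditions: CDI, THF, rt; then 4, rt to 50 °C
Reagents that add atoms: none
Why: CDI-mediated amide coupling, in which acid 3 is activated as acyl imidazole 5 and this acylates the amine of 4 as the released imidazole frees it from its hydrochloride, while the pyrrole N–H is too weakly nucleophilic to compete.

Step 3
Reactants: 2 the gramine; 6 dimethyl 2-(1H-pyrrole-2-carboxamido)malonate
Product: 8 dimethyl 2-[(6-bromo-4-methoxy-1H-indol-3-yl)methyl]-2-(1H-pyrrole-2-carboxamido)malonate, via 3-methyleneindolenine 7 (not isolated)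
Conditions: NaOMe (0.15 equiv), 6 (1.2 equiv), toluene, reflux, N2 sweep
Reagents that add atoms: none
Why: Gramine alkylation of an acylaminomalonate by elimination–addition, in which base-assisted loss of dimethylamine from 2 gives 3-methyleneindolenine 7 and the malonate enolate of 6 (its most acidic site) traps it in a Michael-type addition, the amine being swept out to drive the reaction.

Step 4
Reactants: 8 dimethyl 2-[(6-bromo-4-methoxy-1H-indol-3-yl)methyl]-2-(1H-pyrrole-2-carboxamido)malonate
Product: 10 methyl N-(1H-pyrrole-2-carbonyl)-6-bromo-4-methoxytryptophanate (racemic), via malonic half-acid 9 (not isolated)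
Conditions: KOH (1.05 equiv), MeOH/H2O, 0 °C to rt; 1 M HCl; then 1,4-dioxane, 100 °C
Reagents that add atoms: none
Why: Mono-saponification of a geminal diester followed by thermal decarboxylation of the acylaminomalonic half-acid 9 (malonic ester route to tryptophans), in which the first carboxylate shields the second ester from hydroxide and the alpha stereocentre forms without control as the racemate, which is acceptable because it later becomes oxazole C4.

Step 5
Reactants: 10 methyl N-(1H-pyrrole-2-carbonyl)-6-bromo-4-methoxytryptophanate (racemic)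
Product: 13 methyl 5-(6-bromo-4-methoxy-1H-indol-3-yl)-2-(1H-pyrrol-2-yl)oxazole-4-carboxylate, via 3-alkylideneindolenine 11 (not isolated), via oxazoline 12 (not isolated)
Conditions: DDQ (2.2 equiv), anhydrous THF, 4 Å MS, reflux
Reagents that add atoms: none
Why: DDQ should abstract hydride from the CH2 next to indole C3 of 10 (the tryptophan beta carbon), because the resulting cation is a vinylogous iminium ion of N1, and loss of the N1 proton gives the neutral 3-alkylidene-3H-indole 11. The amide oxygen then adds to the exocyclic carbon of 11 in a 5-exo-trig closure that forms the O1–C5 bond and oxazoline 12, and a second equivalent of DDQ removes the C5 and C4 hydrogens to aromatize the ring. The closest known reaction type is the DDQ oxidative cyclization of N-acyltryptophan esters to 5-(indol-3-yl)oxazole-4-carboxylates in hot anhydrous THF. The two stereocentres of 12 are transient and vanish on aromatization, so no stereocentre is set and the racemic nature of 10 is irrelevant. The step needs site selectivity for the indolic CH2 and chemoselectivity over the pyrrole: the free indole N–H secures the first (the 4-methoxy group is not in conjugation with the cation and only crowds the peri position), and the acyl deactivation of the pyrrole together with the absence of any other benzylic C–H secures the second. Water is excluded because it would intercept 11 and give the 3-acylindole instead of the ring.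

Step 6
Reactants: 13 methyl 5-(6-bromo-4-methoxy-1H-indol-3-yl)-2-(1H-pyrrol-2-yl)oxazole-4-carboxylate
Product: 14 methyl 5-(6-bromo-4-methoxy-1-tosyl-1H-indol-3-yl)-2-(1-tosyl-1H-pyrrol-2-yl)oxazole-4-carboxylate
Conditions: NaH (2.5 equiv), TsCl (2.4 equiv), DMF, 0 °C to rt
Reagents that add atoms: p-toluenesulfonyl chloride, Cc1ccc(cc1)S(Cl)(=O)=O
Why: N-sulfonylation of the indolide and pyrrolide anions formed by NaH (the methyl ester is inert), which switches off both electron-rich azoles toward electrophilic iodine in step 8.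

Step 7
Reactants: 14 methyl 5-(6-bromo-4-methoxy-1-tosyl-1H-indol-3-yl)-2-(1-tosyl-1H-pyrrol-2-yl)oxazole-4-carboxylate
Product: 16 5-(6-bromo-4-methoxy-1-tosyl-1H-indol-3-yl)-2-(1-tosyl-1H-pyrrol-2-yl)oxazole-4-carboxylic acid, via trimethylstannyl ester 15 (not isolated)
Conditions: Me3SnOH (5 equiv), ClCH2CH2Cl, 80 °C; then 1 M HCl
Reagents that add atoms: trimethyltin hydroxide, C[Sn](C)(C)O
Why: Me3SnOH-mediated methyl ester hydrolysis, a near-neutral acyl substitution that should cleave the ester through stannyl ester 15 while the N-sulfonyl azoles, which hydroxide in methanol would attack, survive.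

Step 8
Reactants: 16 5-(6-bromo-4-methoxy-1-tosyl-1H-indol-3-yl)-2-(1-tosyl-1H-pyrrol-2-yl)oxazole-4-carboxylic acid
Product: 18 6-bromo-3-[4-iodo-2-(1-tosyl-1H-pyrrol-2-yl)oxazol-5-yl]-4-methoxy-1-tosyl-1H-indole, via acyl hypoiodite 17 (not isolated)
Conditions: I2 (3 equiv), K3PO4 (1 equiv), MeCN, 100 °C, sealed tube
Reagents that add atoms: iodine, II
Why: Transition-metal-free decarboxylative ipso-iodination of a heteroaromatic carboxylic acid (Hunsdiecker-type halodecarboxylation), in which the carboxylate forms acyl hypoiodite 17 and this delivers iodine to the ipso carbon C4 with loss of CO2, so the iodine can only enter where the ester stood while the tosyl groups keep pyrrole and indole from being iodinated.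

Step 9
Reactants: 18 6-bromo-3-[4-iodo-2-(1-tosyl-1H-pyrrol-2-yl)oxazol-5-yl]-4-methoxy-1-tosyl-1H-indole
Product: 19 6-bromo-3-[4-iodo-2-(1H-pyrrol-2-yl)oxazol-5-yl]-4-methoxy-1H-indole (target)
Conditions: KOH (6 equiv), MeOH/THF, 50 °C
Reagents that add atoms: none
Why: Nucleophilic cleavage of the N–S bonds of the N-sulfonyl indole and N-sulfonyl pyrrole by hydroxide/methoxide (base-mediated detosylation), to which the aryl bromide, the 4-iodooxazole and the methyl ether are inert.

**Compound list**
1 | 6-bromo-4-methoxy-1H-indole | COc1cc(Br)cc2[nH]ccc12 | starting material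
2 | 1-(6-bromo-4-methoxy-1H-indol-3-yl)-N,N-dimethylmethanamine | CN(C)Cc1c[nH]c2cc(Br)cc(OC)c12 | intermediate
3 | 1H-pyrrole-2-carboxylic acid | OC(=O)c1ccc[nH]1 | starting material
4 | dimethyl aminomalonate hydrochloride | COC(=O)C(N)C(=O)OC.Cl | starting material
5 | (1H-imidazol-1-yl)(1H-pyrrol-2-yl)methanone | O=C(c1ccc[nH]1)n1ccnc1 | intermediate
6 | dimethyl 2-(1H-pyrrole-2-carboxamido)malonate | COC(=O)C(NC(=O)c1ccc[nH]1)C(=O)OC | intermediate
7 | 6-bromo-4-methoxy-3-methylidene-3H-indole | C=C1C=Nc2cc(Br)cc(OC)c12 | intermediate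
8 | dimethyl 2-[(6-bromo-4-methoxy-1H-indol-3-yl)methyl]-2-(1H-pyrrole-2-carboxamido)malonate | COC(=O)C(Cc1c[nH]c2cc(Br)cc(OC)c12)(NC(=O)c1ccc[nH]1)C(=O)OC | intermediate
9 | 2-[(6-bromo-4-methoxy-1H-indol-3-yl)methyl]-3-methoxy-3-oxo-2-(1H-pyrrole-2-carboxamido)propanoic acid (racemic) | COC(=O)C(Cc1c[nH]c2cc(Br)cc(OC)c12)(NC(=O)c1ccc[nH]1)C(O)=O | intermediate
10 | methyl N-(1H-pyrrole-2-carbonyl)-6-bromo-4-methoxytryptophanate (racemic) | COC(=O)C(Cc1c[nH]c2cc(Br)cc(OC)c12)NC(=O)c1ccc[nH]1 | intermediate
11 | methyl 3-(6-bromo-4-methoxy-3H-indol-3-ylidene)-2-(1H-pyrrole-2-carboxamido)propanoate (racemic) | COC(=O)C(NC(=O)c1ccc[nH]1)C=C1C=Nc2cc(Br)cc(OC)c12 | intermediate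
12 | methyl 5-(6-bromo-4-methoxy-1H-indol-3-yl)-2-(1H-pyrrol-2-yl)-4,5-dihydrooxazole-4-carboxylate (racemic, mixture of diastereomers) | COC(=O)C1N=C(c2ccc[nH]2)OC1c1c[nH]c2cc(Br)cc(OC)c12 | intermediate
13 | methyl 5-(6-bromo-4-methoxy-1H-indol-3-yl)-2-(1H-pyrrol-2-yl)oxazole-4-carboxylate | COC(=O)c1nc(-c2ccc[nH]2)oc1-c1c[nH]c2cc(Br)cc(OC)c12 | intermediate
14 | methyl 5-(6-bromo-4-methoxy-1-tosyl-1H-indol-3-yl)-2-(1-tosyl-1H-pyrrol-2-yl)oxazole-4-carboxylate | COC(=O)c1nc(-c2cccn2S(=O)(=O)c2ccc(C)cc2)oc1-c1cn(S(=O)(=O)c2ccc(C)cc2)c2cc(Br)cc(OC)c12 | intermediate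
15 | trimethylstannyl 5-(6-bromo-4-methoxy-1-tosyl-1H-indol-3-yl)-2-(1-tosyl-1H-pyrrol-2-yl)oxazole-4-carboxylate | C[Sn](C)(C)OC(=O)c1nc(-c2cccn2S(=O)(=O)c2ccc(C)cc2)oc1-c1cn(S(=O)(=O)c2ccc(C)cc2)c2cc(Br)cc(OC)c12 | intermediate
16 | 5-(6-bromo-4-methoxy-1-tosyl-1H-indol-3-yl)-2-(1-tosyl-1H-pyrrol-2-yl)oxazole-4-carboxylic acid | OC(=O)c1nc(-c2cccn2S(=O)(=O)c2ccc(C)cc2)oc1-c1cn(S(=O)(=O)c2ccc(C)cc2)c2cc(Br)cc(OC)c12 | intermediate
17 | 5-(6-bromo-4-methoxy-1-tosyl-1H-indol-3-yl)-2-(1-tosyl-1H-pyrrol-2-yl)oxazole-4-carbonyl hypoiodite | IOC(=O)c1nc(-c2cccn2S(=O)(=O)c2ccc(C)cc2)oc1-c1cn(S(=O)(=O)c2ccc(C)cc2)c2cc(Br)cc(OC)c12 | intermediate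
18 | 6-bromo-3-[4-iodo-2-(1-tosyl-1H-pyrrol-2-yl)oxazol-5-yl]-4-methoxy-1-tosyl-1H-indole | COc1cc(Br)cc2c1c(-c1oc(-c3cccn3S(=O)(=O)c3ccc(C)cc3)nc1I)cn2S(=O)(=O)c1ccc(C)cc1 | intermediate
19 | 6-bromo-3-[4-iodo-2-(1H-pyrrol-2-yl)oxazol-5-yl]-4-methoxy-1H-indole | COc1cc(Br)cc2[nH]cc(-c3oc(-c4ccc[nH]4)nc3I)c12 | target

**Step count**
Total step count: 9.
Longest linear sequence: 8 steps (1 → 2 → 8 → 10 → 13 → 14 → 16 → 18 → 19; step 2 is a one-step side branch).

**Steps most likely to fail**

1. Step 5. Ring closure by the amide oxygen at the peri-crowded exocyclic carbon may lag behind hydride abstraction, so that the alkylideneindolenine is oxidized further or captured by traces of water before the ring forms. Fallback: starting from 10, the oxidation is run on purpose in wet THF (DDQ, THF/H2O 9:1, rt), so that water intercepts the cation and the side chain is oxidized to the ketone methyl 3-(6-bromo-4-methoxy-1H-indol-3-yl)-3-oxo-2-(1H-pyrrole-2-carboxamido)propanoate F1. A Robinson–Gabriel cyclodehydration of this beta-keto amide (PPh3, I2, Et3N, CH2Cl2, rt) then forms the O1–C5 bond by dehydration and returns to the route at 13.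

2. Step 8. Protodecarboxylation may outrun iodine transfer at 100 °C, or the acyl hypoiodite may pass iodine intermolecularly to the methoxy-activated benzenoid ring instead of to the ipso carbon. Fallback: starting from 16, the carboxyl group is removed first by silver-catalysed protodecarboxylation (Ag2CO3 cat., AcOH, DMSO, 120 °C) to give 6-bromo-4-methoxy-1-tosyl-3-[2-(1-tosyl-1H-pyrrol-2-yl)oxazol-5-yl]-1H-indole F2. Electrophilic aromatic iodination (NIS, TFA cat., MeCN, rt) then goes to oxazole C4, the only free oxazole carbon, because both sulfonylated azoles are deactivated; this returns to the route at 18.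

3. Step 7. The N-sulfonyl groups may be lost from the pyrrole or the indole, or cleavage of the hindered ester may stay incomplete. Fallback: the order of events is reversed. Starting from 13, the ester is hydrolysed before any protecting group is present (LiOH, THF/MeOH/H2O, 50 °C) to give 5-(6-bromo-4-methoxy-1H-indol-3-yl)-2-(1H-pyrrol-2-yl)oxazole-4-carboxylic acid F3. Its trisodium salt is then N-sulfonylated on both azoles (NaH 3.5 equiv, TsCl 2.3 equiv, DMF, 0 °C to rt), and an aqueous NaHCO3 work-up hydrolyses any mixed carboxylic–sulfonic anhydride; this returns to the route at 16.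

Further compounds
F1 | step 5 | methyl 3-(6-bromo-4-methoxy-1H-indol-3-yl)-3-oxo-2-(1H-pyrrole-2-carboxamido)propanoate (racemic) | COC(=O)C(NC(=O)c1ccc[nH]1)C(=O)c1c[nH]c2cc(Br)cc(OC)c12
F2 | step 8 | 6-bromo-4-methoxy-1-tosyl-3-[2-(1-tosyl-1H-pyrrol-2-yl)oxazol-5-yl]-1H-indole | COc1cc(Br)cc2c1c(-c1cnc(-c3cccn3S(=O)(=O)c3ccc(C)cc3)o1)cn2S(=O)(=O)c1ccc(C)cc1
F3 | step 7 | 5-(6-bromo-4-methoxy-1H-indol-3-yl)-2-(1H-pyrrol-2-yl)oxazole-4-carboxylic acid | OC(=O)c1nc(-c2ccc[nH]2)oc1-c1c[nH]c2cc(Br)cc(OC)c12
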